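**Plan**
Cuts: first the five benzyl-type groups (O2- and O4-benzyl, which hold the uracil ring as an aromatic 2,4-dialkoxypyrimidine; N7-CH2OBn; two aryl O-benzyl). Next the bond between the ketone carbon on C6 and C1 of the 4-hydroxy-3-methoxyphenyl ring. Last, C5–aryl, C6–CHO, C2–O/C4–O and N7–C of the bicycle.
Enabling feature: in the aroyl ring the ketone sits on C1, C2 bears only H and C3 bears OMe. C1≡C2 can therefore be the triple bond of a 3-methoxyaryne, whose OMe neighbour sends a carbon nucleophile to C1 and the proton to C2. The ketone carbon on pyrrole C6 can be that nucleophile, as the carbene-bound acyl anion of a 6-carbaldehyde.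
Forward: no ring is built. The purchased pyrrolo[2,3-d]pyrimidine is dressed in the order N7, C4/C2, C6, C5 (steps 1–4). The o-silylaryl triflate is made from O-benzylvanillin (steps 5–8). The halves are joined by carbene-catalysed aryne hydroacylation (step 9), and one hydrogenolysis frees all heteroatoms (step 10).
Stereochemistry: the target has no stereocentre and no double-bond geometry. Only regiochemistry must be set (C5 versus C6 of the pyrrole ring, C1 versus C2 of the aryne).

Key step: step 9

Assumption: the 2,4-dihydroxypyrimidine freed in the last step is taken to rest as the 2,4-dioxo (lactam) tautomer drawn for the target.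

Step 1
Reactants: 1 2,4-dichloro-5-iodo-7H-pyrrolo[2,3-d]pyrimidine
Product: 3 7-[(benzyloxy)methyl]-2,4-dichloro-5-iodo-7H-pyrrolo[2,3-d]pyrimidine, via sodium salt 2 (not isolated)
Conditions: NaH, DMF, 0 °C; BOMCl, 0 °C to rt
Reagents that add atoms: benzyl chloromethyl ether (BOMCl), ClCOCc1ccccc1
Why: SN2 N-alkylation of the pyrrole-type anion at N7, the normal alkylation site of 7-deazapurines, should put on a benzyloxymethyl group that later keeps the aryne away from nitrogen, assists C6 lithiation through its ether oxygen and leaves under hydrogenolysis.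

Step 2
Reactants: 3 7-[(benzyloxy)methyl]-2,4-dichloro-5-iodo-7H-pyrrolo[2,3-d]pyrimidine
Product: 5 2,4-bis(benzyloxy)-7-[(benzyloxy)methyl]-5-iodo-7H-pyrrolo[2,3-d]pyrimidine, via 2-chloro monoether 4 (not isolated)
Conditions: BnOH, NaH, 1,4-dioxane, rt to 95 °C
Reagents that add atoms: benzyl alcohol, OCc1ccccc1
Why: Double nucleophilic aromatic substitution (addition–elimination) on the π-deficient pyrimidine ring should replace C4–Cl first and C2–Cl on heating, whereas the C5–I bond on the π-excessive pyrrole ring offers no Meisenheimer pathway and is known to survive hot alkoxide in 4-chloro-5-iodo-7-deazapurines.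

Step 3
Reactants: 5 2,4-bis(benzyloxy)-7-[(benzyloxy)methyl]-5-iodo-7H-pyrrolo[2,3-d]pyrimidine
Product: 8 2,4-bis(benzyloxy)-7-[(benzyloxy)methyl]-5-iodo-7H-pyrrolo[2,3-d]pyrimidine-6-carbaldehyde, via C6 lithio species 6 (not isolated), via lithium aminoalkoxide 7 (not isolated)
Conditions: LiN(iPr)2, THF, −78 °C; DMF, −78 to −40 °C; AcOH
Reagents that add atoms: N,N-dimethylformamide, CN(C)C=O
Why: Directed lithiation and formylation: C6–H is the only ring C–H, it is acidified by N7 and the neighbouring iodine and reached through chelation by the BOM oxygen, a lithium amide does not exchange iodine, the 6-lithio-5-iodo arrangement is already the more stable carbanion so iodine has no reason to migrate, and DMF gives an aminoalkoxide that holds until the acid quench.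

Step 4
Reactants: 8 2,4-bis(benzyloxy)-7-[(benzyloxy)methyl]-5-iodo-7H-pyrrolo[2,3-d]pyrimidine-6-carbaldehyde; 9 [4-(benzyloxy)-3-methoxyphenyl]boronic acid
Product: 10 2,4-bis(benzyloxy)-5-[4-(benzyloxy)-3-methoxyphenyl]-7-[(benzyloxy)methyl]-7H-pyrrolo[2,3-d]pyrimidine-6-carbaldehyde
Conditions: Pd(dppf)Cl2 (5 mol %), K2CO3, 1,4-dioxane/H2O, 85 °C
Reagents that add atoms: none
Why: Suzuki–Miyaura coupling, in which zerovalent palladium inserts into the C5–I bond (helped by the ortho formyl group) and transmetalation and reductive elimination follow, should place the aryl ring at C5, and the benzyl ethers, the BOM group and the non-enolisable aldehyde tolerate aqueous carbonate.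

Step 5
Reactants: 11 4-(benzyloxy)-3-methoxybenzaldehyde (O-benzylvanillin)
Product: 13 4-(benzyloxy)-3-methoxyphenol, via aryl formate 12 (not isolated)
Conditions: mCPBA, CH2Cl2, 0 °C to rt; then K2CO3 (cat.), MeOH, rt
Reagents that add atoms: 3-chloroperoxybenzoic acid (mCPBA), OOC(=O)c1cccc(Cl)c1
Why: Baeyer–Villiger oxidation of an electron-rich benzaldehyde, in which the aryl group migrates in the Criegee adduct in preference to hydride, should give formate 12, and base-catalysed methanolysis should free the phenol.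

Step 6
Reactants: 13 4-(benzyloxy)-3-methoxyphenol
Product: 14 4-(benzyloxy)-3-methoxyphenyl isopropylcarbamate
Conditions: iPrNCO, Et3N (cat.), CH2Cl2, rt
Reagents that add atoms: isopropyl isocyanate, CC(C)N=C=O
Why: Base-catalysed addition of the phenol to the isocyanate should give the secondary carbamate, chosen because it directs metalation after N-silylation and can later be removed under mild base by an E1cB path.

Step 7
Reactants: 14 4-(benzyloxy)-3-methoxyphenyl isopropylcarbamate
Product: 18 4-(benzyloxy)-3-methoxy-2-(trimethylsilyl)phenyl isopropylcarbamate, via N-silyl carbamate 15 (not isolated), via C2 aryllithium 16 (not isolated), via disilyl carbamate 17 (not isolated)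
Conditions: TBSOTf, TMEDA, Et2O, 0 °C to rt; n-BuLi, TMEDA, −78 °C; TMSCl, −78 °C to rt; aq. NaHSO4
Reagents that add atoms: chlorotrimethylsilane, C[Si](C)(C)Cl; tert-butyldimethylsilyl triflate (its atoms are held only in 15 to 17), CC(C)(C)[Si](C)(C)OS(=O)(=O)C(F)(F)F
Why: Directed ortho-metalation, in which the N-silylated carbamate on C1 and the methoxy group on C3 cooperate so that the C2–H between them is removed, should be followed by C-silylation faster than anionic Fries migration at −78 °C, n-BuLi/TMEDA at this temperature should leave the benzylic O–CH2 alone, and the acidic work-up takes off the N-silyl group only.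

Step 8
Reactants: 18 4-(benzyloxy)-3-methoxy-2-(trimethylsilyl)phenyl isopropylcarbamate
Product: 20 4-(benzyloxy)-3-methoxy-2-(trimethylsilyl)phenyl trifluoromethanesulfonate, via silylphenol 19 (not isolated)
Conditions: DBU, Et2NH, MeCN, 40 °C; then PhNTf2, rt
Reagents that add atoms: N-phenylbis(trifluoromethanesulfonimide), O=S(=O)(N(c1ccccc1)S(=O)(=O)C(F)(F)F)C(F)(F)F
Why: E1cB carbamate cleavage (DBU removes N–H, the phenoxide of 19 leaves, Et2NH traps the isocyanate as a urea) followed by O-sulfonylation in the same flask avoids acid, which would protodesilylate the electron-rich arylsilane.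

Step 9
Reactants: 10 2,4-bis(benzyloxy)-5-[4-(benzyloxy)-3-methoxyphenyl]-7-[(benzyloxy)methyl]-7H-pyrrolo[2,3-d]pyrimidine-6-carbaldehyde; 20 4-(benzyloxy)-3-methoxy-2-(trimethylsilyl)phenyl trifluoromethanesulfonate
Product: 23 {2,4-bis(benzyloxy)-5-[4-(benzyloxy)-3-methoxyphenyl]-7-[(benzyloxy)methyl]-7H-pyrrolo[2,3-d]pyrimidin-6-yl}[4-(benzyloxy)-3-methoxyphenyl]methanone, via aryne 21 (not isolated), via Breslow enaminol 22 (not isolated)
Conditions: 3-mesityl-5,6,7,8-tetrahydro-4H-cyclohepta[d]thiazol-3-ium perchlorate (20 mol %), KOtBu (20 mol %), KF, 18-crown-6, THF, 25 °C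
Reagents that add atoms: 3-mesityl-5,6,7,8-tetrahydro-4H-cyclohepta[d]thiazol-3-ium perchlorate (catalyst, its atoms are held only in 22), Cc1cc(C)c(c(C)c1)-[n+]1csc2CCCCCc12.[O-]Cl(=O)(=O)=O
Why: KOtBu frees the thiazol-2-ylidene, which adds to the C6 formyl group of 10 and after proton shift gives Breslow enaminol 22, while fluoride attacks silicon in 20 and expels triflate so that aryne 21 is fed in slowly. The nucleophilic enaminol carbon bonds to aryne C1, the aryl anion developing at C2 takes the enaminol O–H proton, and collapse of the alkoxide releases ketone 23 and the carbene. The closest known reaction type is the N-heterocyclic-carbene-catalysed intermolecular hydroacylation of arynes with aromatic and heteroaromatic aldehydes; no ring is closed and no stereocentre is made. The step needs attack at C1 and not at C2: the σ-withdrawing C3 methoxy group beside the triple bond widens the internal angle at C1, stabilises negative charge on the adjacent C2 and shields C2 sterically, and the C4 benzyloxy group (meta to C2, para to C1) pulls the same way. It also needs the aryne to meet carbon only, which is secured because every N–H and O–H of both partners is masked (O2, O4, N7, both phenols), and self-benzoin of the flanked aldehyde should be slow. Holding the uracil ring as an aromatic 2,4-bis(benzyloxy)pyrimidine removes the vinylogous-urea push into C6 and keeps the formyl group electrophilic enough for carbene addition.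

Step 10
Reactants: 23 {2,4-bis(benzyloxy)-5-[4-(benzyloxy)-3-methoxyphenyl]-7-[(benzyloxy)methyl]-7H-pyrrolo[2,3-d]pyrimidin-6-yl}[4-(benzyloxy)-3-methoxyphenyl]methanone
Product: 25 rigidin D, via N7-hydroxymethyl compound 24 (not isolated)
Conditions: H2 (1 atm), Pd(OH)2/C, THF/MeOH, rt; filter; Et3N, MeOH, 40 °C
Reagents that add atoms: none
Why: Catalytic hydrogenolysis should cleave all five benzylic C–O bonds at once (two imidate-type O-benzyl groups that unveil the uracil ring, two aryl benzyl ethers, the BOM benzyl), the 2-acylpyrrole ketone is a vinylogous amide and should resist reduction at one atmosphere, and hemiaminal 24 should lose formaldehyde under mild base.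

**Compound list**
1 | 2,4-dichloro-5-iodo-7H-pyrrolo[2,3-d]pyrimidine | Clc1nc(Cl)c2c(I)c[nH]c2n1 | starting material
2 | sodium salt of 1 (formed in the flask) | [Na+].Clc1nc(Cl)c2c(I)c[n-]c2n1 | intermediate
3 | 7-[(benzyloxy)methyl]-2,4-dichloro-5-iodo-7H-pyrrolo[2,3-d]pyrimidine | Clc1nc(Cl)c2c(I)cn(COCc3ccccc3)c2n1 | intermediate
4 | 4-(benzyloxy)-7-[(benzyloxy)methyl]-2-chloro-5-iodo-7H-pyrrolo[2,3-d]pyrimidine (formed in the flask) | Clc1nc(OCc3ccccc3)c2c(I)cn(COCc4ccccc4)c2n1 | intermediate
5 | 2,4-bis(benzyloxy)-7-[(benzyloxy)methyl]-5-iodo-7H-pyrrolo[2,3-d]pyrimidine | Ic1cn(COCc2ccccc2)c2nc(OCc3ccccc3)nc(OCc3ccccc3)c12 | intermediate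
6 | 6-lithio derivative of 5 (formed in the flask) | [Li]c1c(I)c2c(OCc3ccccc3)nc(OCc3ccccc3)nc2n1COCc1ccccc1 | intermediate
7 | lithium (dimethylamino)alkoxide from 6 and DMF (formed in the flask, racemic) | [Li]OC(N(C)C)c1c(I)c2c(OCc3ccccc3)nc(OCc3ccccc3)nc2n1COCc1ccccc1 | intermediate
8 | 2,4-bis(benzyloxy)-7-[(benzyloxy)methyl]-5-iodo-7H-pyrrolo[2,3-d]pyrimidine-6-carbaldehyde | O=Cc1c(I)c2c(OCc3ccccc3)nc(OCc3ccccc3)nc2n1COCc1ccccc1 | intermediate
9 | [4-(benzyloxy)-3-methoxyphenyl]boronic acid | COc1cc(B(O)O)ccc1OCc1ccccc1 | starting material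
10 | 2,4-bis(benzyloxy)-5-[4-(benzyloxy)-3-methoxyphenyl]-7-[(benzyloxy)methyl]-7H-pyrrolo[2,3-d]pyrimidine-6-carbaldehyde | O=Cc1c(-c2ccc(OCc3ccccc3)c(OC)c2)c2c(OCc3ccccc3)nc(OCc3ccccc3)nc2n1COCc1ccccc1 | intermediate
11 | 4-(benzyloxy)-3-methoxybenzaldehyde | COc1cc(C=O)ccc1OCc1ccccc1 | starting material
12 | 4-(benzyloxy)-3-methoxyphenyl formate (formed in the flask) | COc1cc(OC=O)ccc1OCc1ccccc1 | intermediate
13 | 4-(benzyloxy)-3-methoxyphenol | COc1cc(O)ccc1OCc1ccccc1 | intermediate
14 | 4-(benzyloxy)-3-methoxyphenyl isopropylcarbamate | COc1cc(OC(=O)NC(C)C)ccc1OCc1ccccc1 | intermediate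
15 | 4-(benzyloxy)-3-methoxyphenyl N-(tert-butyldimethylsilyl)-N-isopropylcarbamate (formed in the flask) | COc1cc(OC(=O)N(C(C)C)[Si](C)(C)C(C)(C)C)ccc1OCc1ccccc1 | intermediate
16 | 2-lithio derivative of 15 (formed in the flask) | COc1c([Li])c(OC(=O)N(C(C)C)[Si](C)(C)C(C)(C)C)ccc1OCc1ccccc1 | intermediate
17 | 2-(trimethylsilyl) derivative of 15 (formed in the flask) | COc1c([Si](C)(C)C)c(OC(=O)N(C(C)C)[Si](C)(C)C(C)(C)C)ccc1OCc1ccccc1 | intermediate
18 | 4-(benzyloxy)-3-methoxy-2-(trimethylsilyl)phenyl isopropylcarbamate | COc1c([Si](C)(C)C)c(OC(=O)NC(C)C)ccc1OCc1ccccc1 | intermediate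
19 | 4-(benzyloxy)-3-methoxy-2-(trimethylsilyl)phenol (formed in the flask as its DBU salt) | COc1c([Si](C)(C)C)c(O)ccc1OCc1ccccc1 | intermediate
20 | 4-(benzyloxy)-3-methoxy-2-(trimethylsilyl)phenyl trifluoromethanesulfonate | COc1c([Si](C)(C)C)c(OS(=O)(=O)C(F)(F)F)ccc1OCc1ccccc1 | intermediate
21 | 4-(benzyloxy)-3-methoxybenzyne, triple bond C1≡C2 (formed in the flask) | COC1=C(OCc2ccccc2)C=CC#C1 | intermediate
22 | Breslow enaminol from 10 and the thiazol-2-ylidene (formed in the flask, geometry not defined) | OC(=C1SC2=C(CCCCC2)N1c1c(C)cc(C)cc1C)c1c(-c2ccc(OCc3ccccc3)c(OC)c2)c2c(OCc3ccccc3)nc(OCc3ccccc3)nc2n1COCc1ccccc1 | intermediate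
23 | {2,4-bis(benzyloxy)-5-[4-(benzyloxy)-3-methoxyphenyl]-7-[(benzyloxy)methyl]-7H-pyrrolo[2,3-d]pyrimidin-6-yl}[4-(benzyloxy)-3-methoxyphenyl]methanone | COc1cc(ccc1OCc1ccccc1)C(=O)c1c(-c2ccc(OCc3ccccc3)c(OC)c2)c2c(OCc3ccccc3)nc(OCc3ccccc3)nc2n1COCc1ccccc1 | intermediate
24 | 7-(hydroxymethyl)rigidin D (formed in the flask) | COc1cc(ccc1O)C(=O)c1c(-c2ccc(O)c(OC)c2)c2c(=O)[nH]c(=O)[nH]c2n1CO | intermediate
25 | rigidin D, 6-(4-hydroxy-3-methoxybenzoyl)-5-(4-hydroxy-3-methoxyphenyl)-1H-pyrrolo[2,3-d]pyrimidine-2,4(3H,7H)-dione | COc1cc(C(=O)c2[nH]c3[nH]c(=O)[nH]c(=O)c3c2-c2ccc(O)c(OC)c2)ccc1O | target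

**Totals**
Total step count: 10.
Longest linear sequence: 6 (steps 1, 2, 3, 4, 9, 10, or equally steps 5, 6, 7, 8, 9, 10).

**Steps most likely to fail**

Step 9. Carbene addition to a formyl group flanked by the N7 substituent and the C5 aryl ring may be slow. The aryne would then be used up by the free carbene, by tert-butoxide or by self-reaction before the enaminol can meet it.
The fallback sets out from 10 and comes back at 23, with the polarity reversed. Purchased 1-(benzyloxy)-4-bromo-2-methoxybenzene F1 is turned with Mg in THF into [4-(benzyloxy)-3-methoxyphenyl]magnesium bromide F2. This should add to the formyl group of 10 at 0 °C and, after aq. NH4Cl, give the racemic diaryl carbinol F3. Oxidation of this doubly activated carbinol with MnO2 in CH2Cl2 should give 23.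

Step 7. The alkyllithium may metalate C6 or the benzylic O–CH2 (followed by Wittig rearrangement). Silylation at the crowded C2 may also lag behind migration of the carbamoyl group.
The fallback sets out from 13 and comes back at 19. An amide base under acidity control with an in-flask trap replaces kinetic alkyllithium metalation, and the director is removed by reduction instead of elimination.
- 13 is carbamoylated with Et2NCOCl and NaH in THF to 4-(benzyloxy)-3-methoxyphenyl diethylcarbamate F4.
- LiN(iPr)2 in THF at −78 °C, with TMSCl already present, should remove only the most acidic C2–H between the two oxygen substituents and give 4-(benzyloxy)-3-methoxy-2-(trimethylsilyl)phenyl diethylcarbamate F5.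
- LiAlH4 in THF should cleave the carbamate to 19, which is then isolated and triflated with PhNTf2 and DBU, as in the second half of step 8, to give 20.

Step 3. Deprotonation may stay incomplete, iodine may scramble between C5 and C6, or iodine may be lost.
The fallback sets out from 5 and comes back at 10. The order of events is turned round and an electrophilic formylation replaces the anionic one.
- 5 is coupled first with 9 under the conditions of step 4 to give 2,4-bis(benzyloxy)-5-[4-(benzyloxy)-3-methoxyphenyl]-7-[(benzyloxy)methyl]-7H-pyrrolo[2,3-d]pyrimidine F6.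
- Vilsmeier–Haack reaction (POCl3, DMF, 0 °C to rt) at C6, the only free pyrrole carbon, should give the C6 iminium chloride F7.
- Hydrolysis with aq. NaOAc should give 10.

**Further compounds**
F1 | step 9 | 1-(benzyloxy)-4-bromo-2-methoxybenzene (purchased) | COc1cc(Br)ccc1OCc1ccccc1
F2 | step 9 | [4-(benzyloxy)-3-methoxyphenyl]magnesium bromide | COc1cc([Mg]Br)ccc1OCc1ccccc1
F3 | step 9 | {2,4-bis(benzyloxy)-5-[4-(benzyloxy)-3-methoxyphenyl]-7-[(benzyloxy)methyl]-7H-pyrrolo[2,3-d]pyrimidin-6-yl}[4-(benzyloxy)-3-methoxyphenyl]methanol (racemic) | COc1cc(ccc1OCc1ccccc1)C(O)c1c(-c2ccc(OCc3ccccc3)c(OC)c2)c2c(OCc3ccccc3)nc(OCc3ccccc3)nc2n1COCc1ccccc1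
F4 | step 7 | 4-(benzyloxy)-3-methoxyphenyl diethylcarbamate | COc1cc(OC(=O)N(CC)CC)ccc1OCc1ccccc1
F5 | step 7 | 4-(benzyloxy)-3-methoxy-2-(trimethylsilyl)phenyl diethylcarbamate | COc1c([Si](C)(C)C)c(OC(=O)N(CC)CC)ccc1OCc1ccccc1
F6 | step 3 | 2,4-bis(benzyloxy)-5-[4-(benzyloxy)-3-methoxyphenyl]-7-[(benzyloxy)methyl]-7H-pyrrolo[2,3-d]pyrimidine | COc1cc(ccc1OCc1ccccc1)-c1cn(COCc2ccccc2)c2nc(OCc3ccccc3)nc(OCc3ccccc3)c12
F7 | step 3 | C6 (dimethyliminio)methyl chloride of F6 | [Cl-].C[N+](C)=Cc1c(-c2ccc(OCc3ccccc3)c(OC)c2)c2c(OCc3ccccc3)nc(OCc3ccccc3)nc2n1COCc1ccccc1
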